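**Strategy.** Everything rests on building ring B, the fully substituted benzene, from two small fragments. The feature exploited is its resorcinol pattern fused to the alkoxy lactone: the phenol carbon and the lactone C=C come from butenolide diazoketone 7, the CH2O-bearing and ester-oxygen-bearing carbons from siloxyalkyne 11. One photochemical operation (Wolff rearrangement, [2+2] addition, ring opening, six-electron ring closure) forms four ring B C–C bonds and the ring, leaving one C–H para to the phenol. The precursor is a 4-diazoacetyl butenolide whose acetal carbon already has the target configuration, fixed by a 1-phenylethyl auxiliary. Ring A is then attached by esterification and oxidative diaryl ether closure.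

Key step: step 5

Assumption 1: the lactol carbon of the target can epimerize by ring–chain tautomerism, so it is released in the last step under neutral conditions and handled without acid or base.
Assumption 2: the epimers of acetal 5 are taken to differ in solubility; the enantiomer of the alcohol that makes the 2R epimer the less soluble is the one used, and nothing else limits the choice, since the auxiliary is cleaved at the end.

Step 1
Reactants: 1 furan-3-carboxylic acid
Product: 3 2-hydroxy-5-oxo-2,5-dihydrofuran-3-carboxylic acid (racemic lactol), via furan endoperoxide 2 (not isolated)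
Conditions: O2, hν (visible), tetraphenylporphyrin (cat.), i-Pr2NEt, CH2Cl2, −78 °C → rt; then cold aq. HCl to pH 2
Reagents that add atoms: dioxygen, O=O
Why: Singlet oxygen adds across the furan 2,5-positions ([4+2]) and the hindered amine removes the bridgehead proton remote from the carboxylate (Kornblum–DeLaMare-type fragmentation), which should place the lactone carbonyl distal and the lactol carbon next to the carboxyl-bearing carbon; the lactol centre forms racemic and is fixed in step 2.

Step 2
Reactants: 3 2-hydroxy-5-oxo-2,5-dihydrofuran-3-carboxylic acid; 4 enantiopure 1-phenylethanol (the enantiomer whose 2R acetal crystallizes)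
Product: 5 (2R)-5-oxo-2-(1-phenylethoxy)-2,5-dihydrofuran-3-carboxylic acid
Conditions: PPTS (cat.), PhH, reflux (Dean–Stark); crystallization from EtOAc/heptane, mother liquor re-equilibrated with PPTS
Reagents that add atoms: none
Why: Acid-catalysed pseudo-ester (lactol acetal) formation through the acyloxy-stabilised oxocarbenium ion gives two acetal epimers that interconvert under the acid, so crystallization of the 2R epimer with recycling of the mother liquor should set the acetal stereocentre (crystallization-induced diastereomer transformation).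

Step 3
Reactants: 5 (2R)-5-oxo-2-(1-phenylethoxy)-2,5-dihydrofuran-3-carboxylic acid
Product: 7 (5R)-4-(2-diazoacetyl)-5-(1-phenylethoxy)furan-2(5H)-one, via acid chloride 6 (not isolated)
Conditions: 1-chloro-N,N,2-trimethylprop-1-en-1-amine (1.05 equiv), CH2Cl2, 0 °C; then CH2N2 (1.2 equiv), CaO, Et2O, −78 → −30 °C, dark; AcOH quench
Reagents that add atoms: diazomethane, C=[N+]=[N-]
Why: The α-chloroenamine makes the acid chloride without HCl, which spares the acid-labile acetal, and C-acylation of diazomethane (first stage of the Arndt–Eistert sequence) with CaO as HCl scavenger needs only a slight excess of diazomethane at low temperature, which should keep 1,3-dipolar addition to the doubly activated butenolide alkene from competing.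

Step 4
Reactants: 8 tert-butyldimethyl(prop-2-yn-1-yloxy)silane
Product: 11 3-(tert-butyldimethylsilyloxy)-1-(triisopropylsilyloxy)prop-1-yne, via lithium acetylide 9 (not isolated), via lithium ynolate 10 (not isolated)
Conditions: n-BuLi, THF, −78 °C; LiOOt-Bu [from anhydrous t-BuOOH and LiN(SiMe3)2], −78 → 0 °C; TIPSOTf, −78 → 0 °C
Reagents that add atoms: tert-butyl hydroperoxide (as LiOOt-Bu), CC(C)(C)OO; triisopropylsilyl trifluoromethanesulfonate, CC(C)[Si](C(C)C)(C(C)C)OS(=O)(=O)C(F)(F)F
Why: Electrophilic oxygen transfer from the lithium peroxide to acetylide 9 gives ynolate 10, which the bulky, oxophilic silyl triflate should trap on oxygen (acetylide oxidation/O-silylation route to siloxyalkynes).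

Step 5
Reactants: 7 (5R)-4-(2-diazoacetyl)-5-(1-phenylethoxy)furan-2(5H)-one; 11 3-(tert-butyldimethylsilyloxy)-1-(triisopropylsilyloxy)prop-1-yne
Product: 16 (3R)-6-[(tert-butyldimethylsilyloxy)methyl]-7-hydroxy-3-(1-phenylethoxy)-5-(triisopropylsilyloxy)-2-benzofuran-1(3H)-one, via vinylketene 12 (not isolated), via vinylcyclobutenone 13 (not isolated), via dienylketene 14 (not isolated), via cyclohexadienone 15 (not isolated)
Conditions: 11 (1.5 equiv), hν (300 nm, Pyrex), degassed ClCH2CH2Cl, 20 °C; then 80 °C, dark
Reagents that add atoms: none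
Why: Light expels N2 from 7 with migration of the butenolide carbon (Wolff rearrangement) to give vinylketene 12, whose carbonyl carbon bonds to the nucleophilic, CH2OSi-bearing carbon of 11 in a [2+2] addition that gives 4-vinylcyclobutenone 13. Four-electron electrocyclic opening of 13 gives dienylketene 14, ring B is closed by six-electron electrocyclization of the ketene carbon onto the former butenolide α-carbon, and enolization of cyclohexadienone 15 gives the phenol. The closest known reaction is the Danheiser benzannulation of cycloalkenyl diazomethyl ketones with triisopropylsiloxyalkynes to resorcinol monosilyl ethers, the butenolide being only a more electron-poor vinyl partner. No stereocentre is created, and the acetal carbon brought in from 5 is a spectator because no base is present and its C–H takes no part in the pericyclic steps. The selectivity needed is the orientation of the [2+2] step, which the polarisation of the silyl ynol ether secures, so that OTIPS ends up meta to the new phenol and the single C–H para to it; the ring closure has only one terminus available.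

Step 6
Reactants: 16 (3R)-6-[(tert-butyldimethylsilyloxy)methyl]-7-hydroxy-3-(1-phenylethoxy)-5-(triisopropylsilyloxy)-2-benzofuran-1(3H)-one
Product: 17 (3R)-6-[(tert-butyldimethylsilyloxy)methyl]-5,7-dihydroxy-3-(1-phenylethoxy)-2-benzofuran-1(3H)-one
Conditions: TBAF (1.05 equiv), AcOH (1.1 equiv), THF, −20 → 0 °C
Reagents that add atoms: none
Why: Fluoride cleaves an aryl Si–O bond much faster than an alkyl one because phenoxide is the better leaving group, so one equivalent of buffered fluoride at low temperature should remove only the TIPS group (chemoselective desilylation).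

Step 7
Reactants: 18 methyl 2,4-dihydroxy-3,6-dimethylbenzoate
Product: 19 methyl 2-hydroxy-4-methoxy-3,6-dimethylbenzoate
Conditions: MeI (1.1 equiv), K2CO3, acetone, reflux
Reagents that add atoms: iodomethane, CI
Why: Williamson methylation should take place only at the 4-hydroxyl, because the 2-hydroxyl is hydrogen-bonded to the ester carbonyl and flanked by a methyl group.

Step 8
Reactants: 19 methyl 2-hydroxy-4-methoxy-3,6-dimethylbenzoate
Product: 20 2-hydroxy-4-methoxy-3,6-dimethylbenzoic acid
Conditions: KOH, DMSO/H2O, 80 °C; then cold 1 M HCl to pH 2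
Reagents that add atoms: potassium hydroxide, [K+].[OH-]
Why: Poorly solvated hydroxide in aqueous DMSO saponifies the hindered ester by acyl–oxygen cleavage, and cold acidification avoids decarboxylation of the electron-rich salicylic acid.

Step 9
Reactants: 17 (3R)-6-[(tert-butyldimethylsilyloxy)methyl]-5,7-dihydroxy-3-(1-phenylethoxy)-2-benzofuran-1(3H)-one; 20 2-hydroxy-4-methoxy-3,6-dimethylbenzoic acid
Product: 21 (3R)-6-[(tert-butyldimethylsilyloxy)methyl]-7-hydroxy-1-oxo-3-(1-phenylethoxy)-1,3-dihydro-2-benzofuran-5-yl 2-hydroxy-4-methoxy-3,6-dimethylbenzoate (depside)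
Conditions: DCC (1.1 equiv), DMAP (cat.), CH2Cl2, 0 → 20 °C
Reagents that add atoms: none
Why: In this Steglich esterification the 5-hydroxyl of 17 (para to the lactone carbonyl, not chelated) should be the only reactive nucleophile, since the 7-hydroxyl of 17 and the 2-hydroxyl of 20 are both hydrogen-bonded to an ortho carbonyl and flanked on both sides, as in depside syntheses from free ortho-hydroxy acids.

Step 10
Reactants: 21 depside
Product: 22 protected depsidone (ring A oxygen bonded to C4 of the phthalide; TBS ether and 1-phenylethyl acetal retained; acetal carbon R)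
Conditions: PhI(OAc)2 (1.05 equiv), (CF3)2CHOH/CH2Cl2 (1:4), 2 mM, −20 → 0 °C
Reagents that add atoms: none
Why: Two-electron oxidation of the ring B phenol by the trivalent iodine reagent makes its para carbon, the only unsubstituted ring B position, electrophilic, the tethered ring A phenol adds there through a seven-membered transition state and loss of the para proton re-aromatises the ring (oxidative phenol coupling of a depside to a depsidone, in a non-nucleophilic solvent so that nothing external is captured).

Step 11
Reactants: 22 protected depsidone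
Product: 23 depsidone 1-phenylethyl acetal with free CH2OH
Conditions: HF·pyridine, THF/pyridine, 0 → 20 °C
Reagents that add atoms: none
Why: Si–F bond formation drives cleavage of the primary silyl ether under mildly acidic, non-nucleophilic conditions that should leave the aryl ester, the diaryl ether and the mixed acetal untouched.

Step 12
Reactants: 23 depsidone 1-phenylethyl acetal
Product: 24 target depsidone CNP0321962.1, (R)-hydroxyphthalide
Conditions: H2 (1 atm), Pd/C (10% Pd), EtOAc, 20 °C; stop after one equivalent of H2, filter, evaporate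
Reagents that add atoms: none
Why: Catalytic hydrogenolysis cleaves the unhindered secondary benzylic C–O bond of the auxiliary on the side away from the acetal carbon, so the R configuration is retained, while the phthalide C–O bonds on the congested ring B should resist these neutral conditions.

**Compound list**

1 | furan-3-carboxylic acid (3-furoic acid) | OC(=O)c1ccoc1 | starting material
2 | 2,3,7-trioxabicyclo[2.2.1]hept-5-ene-5-carboxylic acid (furan endoperoxide, racemic, not isolated) | OC(=O)C1=CC2OOC1O2 | intermediate
3 | 2-hydroxy-5-oxo-2,5-dihydrofuran-3-carboxylic acid (racemic lactol) | O=C1C=C(C(O)=O)C(O)O1 | intermediate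
4 | 1-phenylethanol (enantiopure; configuration of the auxiliary not encoded in this or any later SMILES) | CC(O)c1ccccc1 | starting material
5 | (2R)-5-oxo-2-(1-phenylethoxy)-2,5-dihydrofuran-3-carboxylic acid | O=C1C=C(C(O)=O)[C@H](OC(C)c2ccccc2)O1 | intermediate
6 | (2R)-5-oxo-2-(1-phenylethoxy)-2,5-dihydrofuran-3-carbonyl chloride (not isolated) | O=C1C=C(C(Cl)=O)[C@H](OC(C)c2ccccc2)O1 | intermediate
7 | (5R)-4-(2-diazoacetyl)-5-(1-phenylethoxy)furan-2(5H)-one | O=C1C=C(C(=O)C=[N+]=[N-])[C@H](OC(C)c2ccccc2)O1 | intermediate
8 | tert-butyldimethyl(prop-2-yn-1-yloxy)silane | C#CCO[Si](C)(C)C(C)(C)C | starting material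
9 | [3-(tert-butyldimethylsilyloxy)prop-1-yn-1-yl]lithium (not isolated) | [Li]C#CCO[Si](C)(C)C(C)(C)C | intermediate
10 | lithium 3-(tert-butyldimethylsilyloxy)prop-1-yn-1-olate (not isolated) | [Li+].[O-]C#CCO[Si](C)(C)C(C)(C)C | intermediate
11 | 3-(tert-butyldimethylsilyloxy)-1-(triisopropylsilyloxy)prop-1-yne | CC(C)[Si](C(C)C)(C(C)C)OC#CCO[Si](C)(C)C(C)(C)C | intermediate
12 | (5R)-4-(2-oxoethenyl)-5-(1-phenylethoxy)furan-2(5H)-one (vinylketene, not isolated) | O=C1C=C(C=C=O)[C@H](OC(C)c2ccccc2)O1 | intermediate
13 | 2-[(tert-butyldimethylsilyloxy)methyl]-4-[(2R)-5-oxo-2-(1-phenylethoxy)-2,5-dihydrofuran-3-yl]-3-(triisopropylsilyloxy)cyclobut-2-en-1-one (either configuration at C4 of the four-membered ring, not isolated) | O=C1C(CO[Si](C)(C)C(C)(C)C)=C(O[Si](C(C)C)(C(C)C)C(C)C)C1C2=CC(=O)O[C@H]2OC(C)c2ccccc2 | intermediate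
14 | 2-[(tert-butyldimethylsilyloxy)methyl]-4-[(2R)-5-oxo-2-(1-phenylethoxy)-2,5-dihydrofuran-3-yl]-3-(triisopropylsilyloxy)buta-1,3-dien-1-one (ketenyl carbon and butenolide cis on the 3,4-double bond, not isolated) | O=C=C(CO[Si](C)(C)C(C)(C)C)/C(O[Si](C(C)C)(C(C)C)C(C)C)=C\C1=CC(=O)O[C@H]1OC(C)c1ccccc1 | intermediate
15 | (3R)-6-[(tert-butyldimethylsilyloxy)methyl]-3-(1-phenylethoxy)-5-(triisopropylsilyloxy)-3,7a-dihydro-2-benzofuran-1,7-dione (either configuration at C7a, not isolated) | O=C1C(CO[Si](C)(C)C(C)(C)C)=C(O[Si](C(C)C)(C(C)C)C(C)C)C=C2C1C(=O)O[C@H]2OC(C)c1ccccc1 | intermediate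
16 | (3R)-6-[(tert-butyldimethylsilyloxy)methyl]-7-hydroxy-3-(1-phenylethoxy)-5-(triisopropylsilyloxy)-2-benzofuran-1(3H)-one | CC(C)[Si](C(C)C)(C(C)C)Oc1c(CO[Si](C)(C)C(C)(C)C)c(O)c2c(c1)[C@H](OC(C)c3ccccc3)OC2=O | intermediate
17 | (3R)-6-[(tert-butyldimethylsilyloxy)methyl]-5,7-dihydroxy-3-(1-phenylethoxy)-2-benzofuran-1(3H)-one | Oc1c(CO[Si](C)(C)C(C)(C)C)c(O)c2c(c1)[C@H](OC(C)c3ccccc3)OC2=O | intermediate
18 | methyl 2,4-dihydroxy-3,6-dimethylbenzoate (methyl atrarate) | COC(=O)c1c(C)cc(O)c(C)c1O | starting material
19 | methyl 2-hydroxy-4-methoxy-3,6-dimethylbenzoate | COC(=O)c1c(C)cc(OC)c(C)c1O | intermediate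
20 | 2-hydroxy-4-methoxy-3,6-dimethylbenzoic acid | OC(=O)c1c(C)cc(OC)c(C)c1O | intermediate
21 | (3R)-6-[(tert-butyldimethylsilyloxy)methyl]-7-hydroxy-1-oxo-3-(1-phenylethoxy)-1,3-dihydro-2-benzofuran-5-yl 2-hydroxy-4-methoxy-3,6-dimethylbenzoate (depside) | COc1cc(C)c(C(=O)Oc2c(CO[Si](C)(C)C(C)(C)C)c(O)c3c(c2)[C@H](OC(C)c2ccccc2)OC3=O)c(O)c1C | intermediate
22 | protected depsidone: seven-membered ester/ether ring between ring A and ring B, CH2OTBS, chelated phenol, (R)-acetal carrying the 1-phenylethyl group | COc1cc(C)c2c(c1C)Oc1c(c(CO[Si](C)(C)C(C)(C)C)c(O)c3c1[C@H](OC(C)c1ccccc1)OC3=O)OC2=O | intermediate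
23 | depsidone with free CH2OH and (R)-acetal carrying the 1-phenylethyl group | COc1cc(C)c2c(c1C)Oc1c(c(CO)c(O)c3c1[C@H](OC(C)c1ccccc1)OC3=O)OC2=O | intermediate
24 | CNP0321962.1, depsidone with (R)-hydroxyphthalide | COc1cc(C)c2c(c1C)Oc1c(c(CO)c(O)c3c1[C@H](O)OC3=O)OC2=O | target

**Totals.** 12 steps in all. The longest linear sequence is 9 steps (steps 1, 2, 3, 5, 6, 9, 10, 11, 12 from furan-3-carboxylic acid).

**Steps most likely to fail**

Step 5. Competing light-driven processes (photoreactions of the butenolide or of the phenol formed, capture of the carbene by the acetal oxygen) or acylation of the product phenol by the vinylketene could outrun the capture of the ketene by the alkyne. The fallback sets out from 7 and comes back at 16, and makes the same vinylketene in the dark. Wolff rearrangement of 7 in aqueous THF with catalytic AgO2CPh, where water captures the ketene (Arndt–Eistert homologation), should give [(2R)-5-oxo-2-(1-phenylethoxy)-2,5-dihydrofuran-3-yl]acetic acid F1. 1-Chloro-N,N,2-trimethylprop-1-en-1-amine would convert it into [(2R)-5-oxo-2-(1-phenylethoxy)-2,5-dihydrofuran-3-yl]acetyl chloride F2. Slow addition of i-Pr2NEt to F2 and 11 in toluene would generate 12 by dehydrochlorination; the thermal ketene–siloxyalkyne [2+2] addition and heating at 80 °C then carry 13 on to 16.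

Step 10. Oxidation could start at the more electron-rich ring A phenol and lead to C–C spiro-coupling or solvent capture at its free para position, and the aryloxyphenol formed could be oxidized further. The fallback sets out from 17 and comes back at 22, and replaces the oxidation by a two-electron coupling. NBS in CH2Cl2 at −40 °C should brominate the only free ring B position (before ring A, whose free para position would compete, is attached) to give (3R)-4-bromo-6-[(tert-butyldimethylsilyloxy)methyl]-5,7-dihydroxy-3-(1-phenylethoxy)-2-benzofuran-1(3H)-one F3. Esterification with 20 under the conditions of step 9 would give (3R)-4-bromo-6-[(tert-butyldimethylsilyloxy)methyl]-7-hydroxy-1-oxo-3-(1-phenylethoxy)-1,3-dihydro-2-benzofuran-5-yl 2-hydroxy-4-methoxy-3,6-dimethylbenzoate F4. Intramolecular Ullmann etherification (CuI, N,N-dimethylglycine, Cs2CO3, dioxane, 90 °C) would then close the seven-membered ring to 22.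

Step 3. 1,3-Dipolar addition of diazomethane to the doubly activated butenolide alkene could compete with C-acylation, and basic species could epimerize the acetal carbon. The fallback sets out from 6 and comes back at 7 without diazomethane. N-Isocyanoiminotriphenylphosphorane in CH2Cl2 adds to the acid chloride through its isocyanide carbon, and water hydrolyses the iminophosphorane to (5R)-4-(2-chloro-2-hydrazinylideneacetyl)-5-(1-phenylethoxy)furan-2(5H)-one F5. ZnBr2 and i-Pr2NH at 0 °C would then remove HCl to give 7.

**Further compounds**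

F1 | step 5 | [(2R)-5-oxo-2-(1-phenylethoxy)-2,5-dihydrofuran-3-yl]acetic acid | O=C1C=C(CC(O)=O)[C@H](OC(C)c2ccccc2)O1
F2 | step 5 | [(2R)-5-oxo-2-(1-phenylethoxy)-2,5-dihydrofuran-3-yl]acetyl chloride | O=C1C=C(CC(Cl)=O)[C@H](OC(C)c2ccccc2)O1
F3 | step 10 | (3R)-4-bromo-6-[(tert-butyldimethylsilyloxy)methyl]-5,7-dihydroxy-3-(1-phenylethoxy)-2-benzofuran-1(3H)-one | Oc1c(CO[Si](C)(C)C(C)(C)C)c(O)c2c(c1Br)[C@H](OC(C)c3ccccc3)OC2=O
F4 | step 10 | (3R)-4-bromo-6-[(tert-butyldimethylsilyloxy)methyl]-7-hydroxy-1-oxo-3-(1-phenylethoxy)-1,3-dihydro-2-benzofuran-5-yl 2-hydroxy-4-methoxy-3,6-dimethylbenzoate | COc1cc(C)c(C(=O)Oc2c(CO[Si](C)(C)C(C)(C)C)c(O)c3c(c2Br)[C@H](OC(C)c2ccccc2)OC3=O)c(O)c1C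
F5 | step 3 | (5R)-4-(2-chloro-2-hydrazinylideneacetyl)-5-(1-phenylethoxy)furan-2(5H)-one | O=C1C=C(C(=O)C(Cl)=NN)[C@H](OC(C)c2ccccc2)O1
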